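Readings and results come from a simulation with made-up constants.

Reagent is charged at twice the substrate, so if one reagent goes with one substrate, the substrate step can use at most half of it. I take the making of open intermediate as a pseudo-first-order step in substrate at the start, with a constant that scales with b, the fraction of the reagent charge still there.

| flask | substrate | partner | reagent | protic impurity | remark | time |
|---|---|---|---|---|---|---|
| Saturday's | 0.25 M | 0.275 M | 0.50 M | 0.075 M | run made earlier |  |
| Wednesday's | 0.25 M | 0.275 M | 0.50 M | 0.037 M | run made earlier |  |
| Tuesday's | 0.25 M | 0.275 M | 0.50 M | 0.056 M | run made earlier |  |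
| Friday's | 0.25 M | 0.55 M | 0.50 M | 0.075 M | run made earlier |  |
| dusk | 0.25 M | 0.275 M | 0.500 M | 0.0750 M | everything together in a closed stirred flask, run for 1.0 h | 1.0 h |
| dawn | 0.25 M | 0.275 M | 0.500 M (fed, over 0.800 h) | 0.0750 M | all but reagent at the start; reagent goes in evenly over 0.800 h, the run ends at 1.0 h | 1.0 h |
| summer | 0.25 M (fed, over 0.800 h) | 0.275 M | 0.500 M | 0.0750 M | all but substrate at the start; substrate goes in evenly over 0.800 h, the run ends at 1.0 h | 1.0 h |
| spring | 0.25 M | 0.275 M | 0.500 M | 0.0750 M | one stirred flow tank at steady state, fed with the mixture as stated, mean residence time 1.0 h |  |

- Saturday's (time / min: open intermediate / %, target / %): 5.00: 20, 0; 15.0: 44, 0; 30.0: 47, 1; 40.0: 50, 3; 60.0: 49, 6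
- Wednesday's (time / min: open intermediate / %, target / %): 5.00: 21, 1; 10.0: 32, 0; 15.0: 40, 0; 30.0: 48, 4; 60.0: 51, 8
- Tuesday's (time / min: open intermediate / %, target / %): 5.00: 17, 1; 15.0: 40, 1; 30.0: 49, 2; 40.0: 54, 7; 60.0: 52, 5
- Friday's (time / min: open intermediate / %, target / %): 12.0: 35, 0; 25.0: 45, 5; 40.0: 44, 5; 50.0: 45, 9; 60.0: 41, 7

(readings scatter by 2 percentage points)

- the stated concentrations are those of everything mixed, before any reaction; amounts are the same in each set-up
- the analysis behind the earlier runs scatters by 2 percentage points, standard deviation
- the feed brings no volume worth counting
- the earlier runs were made in a closed, stirred flask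

- the set-up with the highest amount of open intermediate at the outlet or at the end, in percent of the substrate put in ("none" if the first two lie within 2 percentage points) (dusk / dawn / summer / spring / none)
- amount of open intermediate at the outlet or at the end, in percent of the substrate put in, dusk
- amount of open intermediate at the outlet or at the end, in percent of the substrate put in, dawn
- amount of open intermediate at the outlet or at the end, in percent of the substrate put in, summer
- amount of open intermediate at the outlet or at the end, in percent of the substrate put in, spring

Pool the readings of open intermediate at 5.00 min from Saturday's, Wednesday's and Tuesday's runs, and you get 2.58 /h. Call this reading the filling constant: the fraction of the substrate present that turns per hour at b of one, at this reagent charge. Later in a run, multiply it by b.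

Now build the flask up, as my own reckoning. Take the main step alone with reagent at full strength, and dusk reaches 92.4 % of the substrate as open intermediate. In dawn, reagent arrives evenly and amounts to 0.600 h at full strength, which gives 78.7 %. In summer, substrate arrives evenly, which gives 74.7 %, and the tank in spring gives 72.1 %.

Next let b fall through the substrate step, and dusk drops to 84.0 %. Then add the rest. Saturday's run is the dusk recipe and reads 49 % at 60.0 min, with target at 6 %, so what remains of the first ceiling is a share of 53.0 %. Carrying that share over, I commit to 41.7 % for dawn, 39.6 % for summer and 38.2 % for spring, with dusk ahead.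

The forecast differs. It gives 49 % for dusk, 47 % for dawn, 47 % for summer and 40 % for spring, and names none as best, reasoning that “If selectivity is unchanged by concentration, feeding gains little and only costs time”.

The flask gives 49.6 % in dusk, 46.9 % in dawn, 41.0 % in summer and 34.4 % in spring, so dusk leads by 2.7 percentage points, more than the margin.

    substrate + reagent → open intermediate (k = 0.00160 /M/s)
    reagent + partner → second intermediate (k = 6.60 × 10⁻⁴ /M/s)
    open intermediate + second intermediate → target (k = 5.20 × 10⁻⁴ /M/s)
    2 open intermediate → homo product (k = 1.80 × 10⁻⁴ /M/s)
    substrate + open intermediate → side product (k = 7.30 × 10⁻⁴ /M/s)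
    reagent + protic impurity → quenched reagent (k = 0.00110 /M/s)

In dusk the substrate step had half its turnover up to 1.0 h behind it by 0.192 h, and at 0.192 h open intermediate was made 5.96 times faster than it was used up; at 1.00 h reagent stood at 29 % of its charge, which puts the filling constant, as read from the early runs, at 0.748 /h, with side product at 19.9 %. The neighbour charged with 1.0 M of substrate ends its hour with reagent at 2.2 % of its charge, which puts the same read constant at 0.0568 /h, with substrate at 35.9 % and 46.9 % in side product.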